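**Retrosynthetic overview**
1. Feature: without the catechol ring (C4a, C5, C6, C7, C8, C8a), the ketone ring (C1, C2, C3, C4, C4a, C8a) is a 4-arylcyclohexanone with a mirror plane through C1 and C4. The only stereocentre, C4, is therefore set by telling apart the two enantiotopic α-methylenes (future C2 and C8a), and no bond to C4 is made or broken.
2. Last disconnection: the two O-benzyl groups (on C7 and on naphthalene C4'), removed together by hydrogenolysis.
3. Key disconnection: bonds C4a–C5 and C8a–C8. Carbons C5–C8 come from ethyl 2-benzyloxy-4-(phenylsulfonyl)but-2-enoate (C5 = sulfone carbon, C7 = C–OBn, C8 = ester carbon). It is joined to the (S)-4-arylcyclohex-2-enone by Michael addition, Dieckmann closure and loss of sulfinate.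
4. The enone comes from chiral lithium amide deprotonation/silylation of the ketone, then Saegusa–Ito oxidation. The ketone comes from para-bromination of 5-methoxy-1-naphthol, O-benzylation, Suzuki–Miyaura coupling with the cyclohexenyl boronate ketal, hydrogenation and hydrolysis.
5. Order of rings: the naphthalene and the ketone ring are bought; the catechol ring is the only ring closed (step 11).

Key step: step 11

Assumption: the sense of the enantioselective deprotonation is taken from 4-tert-butylcyclohexanone, where the (R,R)-amide gives the (S)-enol silane; if ketone 7 responds in the opposite sense, the equally available (S,S)-amine is used and nothing else changes.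

Step 1
Reactants: 1 5-methoxynaphthalen-1-ol
Product: 2 4-bromo-5-methoxynaphthalen-1-ol
Conditions: NBS (1.0 equiv), MeCN, −20 → 0 °C, dark
Reagents that add atoms: N-bromosuccinimide, O=C1CCC(=O)N1Br
Why: Electrophilic aromatic bromination with NBS in MeCN is para-selective for 1-naphthols, and on the free naphthol the hydroxyl-bearing ring is clearly the more activated one, so C4 (peri to OMe) should be taken ahead of C8 and C2, a distinction that would be lost after O-benzylation.

Step 2
Reactants: 2 4-bromo-5-methoxynaphthalen-1-ol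
Product: 3 1-(benzyloxy)-4-bromo-5-methoxynaphthalene
Conditions: BnBr (1.1 equiv), K2CO3 (1.5 equiv), DMF, rt
Reagents that add atoms: benzyl bromide, BrCc1ccccc1
Why: Williamson etherification of the naphtholate, which also removes the air sensitivity of the bromonaphthol.

Step 3
Reactants: 3 1-(benzyloxy)-4-bromo-5-methoxynaphthalene; 4 2-(1,4-dioxaspiro[4.5]dec-7-en-8-yl)-4,4,5,5-tetramethyl-1,3,2-dioxaborolane
Product: 5 8-[4-(benzyloxy)-8-methoxynaphthalen-1-yl]-1,4-dioxaspiro[4.5]dec-7-ene
Conditions: Pd(dppf)Cl2 (3 mol %), K2CO3 (2.5 equiv), 1,4-dioxane/H2O, 90 °C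
Reagents that add atoms: none
Why: Suzuki–Miyaura coupling of an aryl bromide with an alkenyl pinacol boronate, in which the bidentate ferrocenyl phosphine handles the electron-rich, peri-hindered bromide and neither ketal nor benzyl ether reacts with aqueous carbonate.

Step 4
Reactants: 5 8-[4-(benzyloxy)-8-methoxynaphthalen-1-yl]-1,4-dioxaspiro[4.5]dec-7-ene
Product: 6 8-[4-(benzyloxy)-8-methoxynaphthalen-1-yl]-1,4-dioxaspiro[4.5]decane
Conditions: H2 (1–4 atm), [Ir(cod)(PCy3)(py)]PF6 (3 mol %), CH2Cl2, rt
Reagents that add atoms: none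
Why: Homogeneous hydrogenation with the cationic iridium catalyst reduces trisubstituted alkenes without hydrogenolysing aryl benzyl ethers as Pd/C would, and the product has a mirror plane, so no stereocentre arises.

Step 5
Reactants: 6 8-[4-(benzyloxy)-8-methoxynaphthalen-1-yl]-1,4-dioxaspiro[4.5]decane
Product: 7 4-[4-(benzyloxy)-8-methoxynaphthalen-1-yl]cyclohexan-1-one
Conditions: 2 M HCl, THF, rt
Reagents that add atoms: water, O
Why: Acid-catalysed ketal hydrolysis under conditions too mild to touch the aryl benzyl or methyl ether.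

Step 6
Reactants: 7 4-[4-(benzyloxy)-8-methoxynaphthalen-1-yl]cyclohexan-1-one
Product: 9 (S)-({4-[4-(benzyloxy)-8-methoxynaphthalen-1-yl]cyclohex-1-en-1-yl}oxy)trimethylsilane, via lithium enolate 8 (not isolated)
Conditions: (R,R)-[PhCH(CH3)]2NH·HCl (1.2 equiv), n-BuLi (2.4 equiv), THF, −78 → 0 °C; 7, −100 °C; Me3SiCl (3 equiv), −100 → −78 °C
Reagents that add atoms: chlorotrimethylsilane, C[Si](C)(C)Cl
Why: Enantioselective deprotonation of a conformationally locked 4-substituted cyclohexanone by a C2-symmetric chiral lithium amide in the presence of LiCl, in which the aryl group sits equatorial, the base takes one of the two enantiotopic axial α-hydrogens and silylation fixes the outcome, so C4 becomes the (S)-stereocentre.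

Step 7
Reactants: 9 (S)-silyl enol ether
Product: 10 (S)-4-[4-(benzyloxy)-8-methoxynaphthalen-1-yl]cyclohex-2-en-1-one
Conditions: Pd(OAc)2 (1.05 equiv), MeCN, rt
Reagents that add atoms: none
Why: Saegusa–Ito oxidation, in which the enol silane gives an oxa-π-allyl complex of divalent palladium and β-hydride elimination places the alkene only on the side fixed in step 6 (next to C4) with release of zerovalent palladium, under neutral conditions that leave C4–H untouched.

Step 8
Reactants: 11 ethyl 2-hydroxybut-3-enoate (racemic)
Product: 12 ethyl 2-(benzyloxy)but-3-enoate (racemic)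
Conditions: BnOC(=NH)CCl3 (1.3 equiv), TfOH (cat.), CH2Cl2/cyclohexane, 0 °C → rt
Reagents that add atoms: benzyl 2,2,2-trichloroacetimidate, N=C(OCc1ccccc1)C(Cl)(Cl)Cl
Why: Acid-catalysed trichloroacetimidate benzylation avoids the base that would move the double bond of this α-hydroxy-β,γ-unsaturated ester into conjugation.

Step 9
Reactants: 12 ethyl 2-(benzyloxy)but-3-enoate; 13 sodium benzenesulfinate
Product: 14 ethyl 2-(benzyloxy)-3-iodo-4-(phenylsulfonyl)butanoate (mixture of diastereomers)
Conditions: I2 (1.2 equiv), 13 (1.5 equiv), EtOAc/H2O, rt, ambient light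
Reagents that add atoms: iodine, [I][I]
Why: Radical iodosulfonylation of a terminal alkene, in which the sulfonyl radical adds to the CH2 terminus and iodine transfer closes the chain, so sulfur ends on the carbon that becomes C5.

Step 10
Reactants: 14 ethyl 2-(benzyloxy)-3-iodo-4-(phenylsulfonyl)butanoate
Product: 16 ethyl 2-(benzyloxy)-4-(phenylsulfonyl)but-2-enoate (E/Z mixture drawn as E), via vinyl sulfone 15 (not isolated)
Conditions: DBU (2 equiv), CH2Cl2, 0 °C → rt
Reagents that add atoms: none
Why: Dehydroiodination of the β-iodo sulfone gives vinyl sulfone 15, and DBU then carries out the known vinyl-to-allyl sulfone isomerisation, driven here by conjugation with the ester and the ether oxygen, which erases the racemic centre and gives an E/Z ratio that does not matter because both isomers give the same anion in step 11.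

Step 11
Reactants: 10 (S)-4-[4-(benzyloxy)-8-methoxynaphthalen-1-yl]cyclohex-2-en-1-one; 16 ethyl 2-(benzyloxy)-4-(phenylsulfonyl)but-2-enoate
Product: 20 (R)-7-(benzyloxy)-4-[4-(benzyloxy)-8-methoxynaphthalen-1-yl]-8-hydroxy-3,4-dihydronaphthalen-1(2H)-one, via lithiated donor 17 (not isolated), via Michael adduct 18 (not isolated), via bicyclic sulfone 19 (not isolated)
Conditions: 16 (1.3 equiv), LiN(SiMe3)2 (1.2 equiv), THF, −78 °C; 10, −78 → 0 °C; DBU (2 equiv), 0 → 40 °C; aq. NH4Cl
Reagents that add atoms: none
Why: Proposed new method: LiN(SiMe3)2 converts either geometric isomer of 16 into the same delocalised anion 17 (the C6–C7 bond rotates freely in its ester-dienolate form), which should add through the sulfone carbon C5 to the enone β-carbon C4a, anti to the C4 naphthyl group, to give 18; the C8a enolate, formed directly or regained from the more stable C5 carbanion by proton shuttling that also re-equilibrates the C6=C7 geometry, then attacks the cis-disposed ester carbonyl C8 in a 6-(enolexo)-exo-trig Dieckmann closure to 19, pulled forward by formation of the C1/C8 diketonate. DBU then removes H-4a while benzenesulfinate leaves C5, helped by the C7 oxygen lone pair acting through C6=C7 (a vinylogous α-alkoxy sulfone) and by the diketonate passing directly into the aromatic C8 phenoxide, so no oxidant is needed and the oxygen pattern (C8–OH from the ester carbon, C7–OBn from the donor) is fixed by the reagent. The closest known reaction types are the Hauser-type Michael–Dieckmann annulation of sulfonyl- or sulfinyl-stabilised benzylic ester anions with cyclohexenones and the γ-selective vinylogous Michael addition of 4-sulfonylcrotonates to enals and enones; what has not been shown is their combination with an acyclic 2-alkoxy donor and a terminating C–H/C–S elimination. No lasting stereocentre is created: C4a (set by the C4 aryl group), C5 and C8a (both epimerisable) all become sp2, and C4 is a spectator whose descriptor changes from S to R only because C4a outranks the naphthyl carbon once the new ring is present. The step needs attack through C5 rather than C7 (C7 is fully substituted), 1,4- rather than 1,2-addition (soft, reversibly adding anion) and C–C bond formation faster than proton loss from the doubly activated C4–H; this is served by keeping 16 in slight excess over the amide so that no free strong base meets 10, by adding 10 at −78 °C and by using only DBU once the mixture is warmed.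

Step 12
Reactants: 20 (R)-7-(benzyloxy)-4-[4-(benzyloxy)-8-methoxynaphthalen-1-yl]-8-hydroxy-3,4-dihydronaphthalen-1(2H)-one
Product: 21 (R)-7,8-dihydroxy-4-(4-hydroxy-8-methoxynaphthalen-1-yl)-3,4-dihydronaphthalen-1(2H)-one
Conditions: H2 (1 atm), Pd/C (10 %), EtOAc/MeOH, rt, work-up under argon
Reagents that add atoms: none
Why: Catalytic hydrogenolysis cleaves both aryl benzyl ethers under neutral conditions in which the methyl ether, the hydrogen-bonded electron-rich aryl ketone and the C4–H stereocentre should be unaffected.

**Compound list**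
1 | 5-methoxynaphthalen-1-ol | COc1cccc2c(O)cccc12 | starting material
2 | 4-bromo-5-methoxynaphthalen-1-ol | COc1cccc2c(O)ccc(Br)c12 | intermediate
3 | 1-(benzyloxy)-4-bromo-5-methoxynaphthalene | COc1cccc2c(OCc3ccccc3)ccc(Br)c12 | intermediate
4 | 2-(1,4-dioxaspiro[4.5]dec-7-en-8-yl)-4,4,5,5-tetramethyl-1,3,2-dioxaborolane | CC1(C)OB(OC1(C)C)C1=CCC2(CC1)OCCO2 | starting material
5 | 8-[4-(benzyloxy)-8-methoxynaphthalen-1-yl]-1,4-dioxaspiro[4.5]dec-7-ene | COc1cccc2c(OCc3ccccc3)ccc(C3=CCC4(CC3)OCCO4)c12 | intermediate
6 | 8-[4-(benzyloxy)-8-methoxynaphthalen-1-yl]-1,4-dioxaspiro[4.5]decane | COc1cccc2c(OCc3ccccc3)ccc(C3CCC4(CC3)OCCO4)c12 | intermediate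
7 | 4-[4-(benzyloxy)-8-methoxynaphthalen-1-yl]cyclohexan-1-one | COc1cccc2c(OCc3ccccc3)ccc(C3CCC(=O)CC3)c12 | intermediate
8 | lithium (S)-4-[4-(benzyloxy)-8-methoxynaphthalen-1-yl]cyclohex-1-en-1-olate | COc1cccc2c(OCc3ccccc3)ccc([C@H]3CCC(O[Li])=CC3)c12 | intermediate (not isolated)
9 | (S)-({4-[4-(benzyloxy)-8-methoxynaphthalen-1-yl]cyclohex-1-en-1-yl}oxy)trimethylsilane | COc1cccc2c(OCc3ccccc3)ccc([C@H]3CCC(O[Si](C)(C)C)=CC3)c12 | intermediate
10 | (S)-4-[4-(benzyloxy)-8-methoxynaphthalen-1-yl]cyclohex-2-en-1-one | COc1cccc2c(OCc3ccccc3)ccc([C@H]3CCC(=O)C=C3)c12 | intermediate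
11 | ethyl 2-hydroxybut-3-enoate (racemic) | C=CC(O)C(=O)OCC | starting material
12 | ethyl 2-(benzyloxy)but-3-enoate (racemic) | C=CC(OCc1ccccc1)C(=O)OCC | intermediate
13 | sodium benzenesulfinate | [Na+].[O-]S(=O)c1ccccc1 | starting material
14 | ethyl 2-(benzyloxy)-3-iodo-4-(phenylsulfonyl)butanoate (diastereomers, racemic) | CCOC(=O)C(OCc1ccccc1)C(I)CS(=O)(=O)c1ccccc1 | intermediate
15 | ethyl (E)-2-(benzyloxy)-4-(phenylsulfonyl)but-3-enoate (racemic) | CCOC(=O)C(OCc1ccccc1)/C=C/S(=O)(=O)c1ccccc1 | intermediate (not isolated)
16 | ethyl 2-(benzyloxy)-4-(phenylsulfonyl)but-2-enoate (E/Z mixture; drawn as the E isomer, ester cis to CH2SO2Ph) | CCOC(=O)/C(OCc1ccccc1)=C\CS(=O)(=O)c1ccccc1 | intermediate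
17 | lithium salt of 16 deprotonated at C4 (delocalised sulfonyl dienolate) | [Li+].CCOC(=O)C(OCc1ccccc1)=C[CH-]S(=O)(=O)c1ccccc1 | intermediate (not isolated)
18 | ethyl (E)-2-(benzyloxy)-4-{(1S,2S)-2-[4-(benzyloxy)-8-methoxynaphthalen-1-yl]-5-oxocyclohexyl}-4-(phenylsulfonyl)but-2-enoate (ring substituents trans; epimers at the sulfone carbon) | COc1cccc2c(OCc3ccccc3)ccc([C@H]3CCC(=O)C[C@@H]3C(/C=C(/OCc3ccccc3)C(=O)OCC)S(=O)(=O)c3ccccc3)c12 | intermediate (not isolated)
19 | (4S,4aR)-7-(benzyloxy)-4-[4-(benzyloxy)-8-methoxynaphthalen-1-yl]-8-hydroxy-5-(phenylsulfonyl)-3,4,4a,5-tetrahydronaphthalen-1(2H)-one (enol form of the C1/C8 diketone; C5 epimers) | COc1cccc2c(OCc3ccccc3)ccc([C@H]3CCC(=O)C4=C(O)C(OCc5ccccc5)=CC(S(=O)(=O)c5ccccc5)[C@H]34)c12 | intermediate (not isolated)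
20 | (R)-7-(benzyloxy)-4-[4-(benzyloxy)-8-methoxynaphthalen-1-yl]-8-hydroxy-3,4-dihydronaphthalen-1(2H)-one | COc1cccc2c(OCc3ccccc3)ccc([C@H]3CCC(=O)c4c3ccc(OCc3ccccc3)c4O)c12 | intermediate
21 | (R)-7,8-dihydroxy-4-(4-hydroxy-8-methoxynaphthalen-1-yl)-3,4-dihydronaphthalen-1(2H)-one | COc1cccc2c(O)ccc([C@H]3CCC(=O)c4c3ccc(O)c4O)c12 | target

**Step count**
Total steps: 12. Longest linear sequence: 9 (steps 1–7, 11, 12). Steps 8–10 form the three-step donor branch.

**Steps most likely to fail**

1. Step 11.
- What may go wrong:
  - attack through C7 or at the carbonyl;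
  - a Michael addition that stalls between two hindered carbons or reverses on warming;
  - ring closure losing out to proton shuttling, or to a second Michael addition from C2 onto C6;
  - slow departure of sulfinate;
  - erosion of enantiopurity by deprotonation of C4–H in unreacted or regenerated enone.
- Fallback (from 10, back at 20): the same ring is built stepwise by known reactions, without a basic conjugate addition.
  - Hosomi–Sakurai allylation of 10 (allyltrimethylsilane, TiCl4, CH2Cl2, −78 °C) should give, anti to the aryl group, (3S,4S)-3-allyl-4-[4-(benzyloxy)-8-methoxynaphthalen-1-yl]cyclohexan-1-one F1.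
  - Lemieux–Johnson cleavage (OsO4 cat., NaIO4, 2,6-lutidine, dioxane/H2O) gives the keto aldehyde F2.
  - Horner–Wadsworth–Emmons reaction of its aldehyde with ethyl 2-(benzyloxy)-2-(diethoxyphosphoryl)acetate (LiCl, DBU, MeCN) gives the 2-benzyloxy enoate F3.
  - KOt-Bu in THF closes C8a–C8 by Dieckmann condensation, the Z isomer being fed in through its dienolate, to give the dihydro compound F4.
  - DDQ (1 equiv, toluene, 0 °C) aromatises the dienol to 20.

2. Step 6.
- What may go wrong: poor discrimination between the two enantiotopic axial α-hydrogens, because the remote and twisted naphthyl group does little more than lock the chair; enolate equilibration before silylation; or induction in the opposite sense.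
- Fallback (from 7, back at 10): catalytic desymmetrising dehydrogenation by enamine oxidation, a reaction known for 4-substituted cyclohexanones. A chiral vicinal primary–tertiary diamine salt condenses with 7, IBX oxidises one of the two enamines, and hydrolysis releases 10. This replaces steps 6 and 7, and the catalyst enantiomer is chosen for the (S)-enone. It makes no compound outside the list (F0).

3. Step 4.
- What may go wrong: slow or incomplete hydrogen uptake at a trisubstituted alkene twisted against the peri-methoxy naphthalene, and catalyst deactivation before full conversion.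
- Fallback (from 5, back at 6): chemoselectivity is given up and the protecting group is put back. Hydrogenation over Pd/C (H2, 4 atm, EtOAc/EtOH) reduces the alkene and cleaves the benzyl ether to give 4-(1,4-dioxaspiro[4.5]decan-8-yl)-5-methoxynaphthalen-1-ol F5. This is re-benzylated (BnBr, K2CO3, DMF) to 6.

**Further compounds**
F1 | step 11 | (3S,4S)-3-allyl-4-[4-(benzyloxy)-8-methoxynaphthalen-1-yl]cyclohexan-1-one | COc1cccc2c(OCc3ccccc3)ccc([C@H]3CCC(=O)C[C@@H]3CC=C)c12
F2 | step 11 | 2-{(1S,2S)-2-[4-(benzyloxy)-8-methoxynaphthalen-1-yl]-5-oxocyclohexyl}acetaldehyde | COc1cccc2c(OCc3ccccc3)ccc([C@H]3CCC(=O)C[C@@H]3CC=O)c12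
F3 | step 11 | ethyl (E)-2-(benzyloxy)-4-{(1S,2S)-2-[4-(benzyloxy)-8-methoxynaphthalen-1-yl]-5-oxocyclohexyl}but-2-enoate | COc1cccc2c(OCc3ccccc3)ccc([C@H]3CCC(=O)C[C@@H]3C/C=C(/OCc3ccccc3)C(=O)OCC)c12
F4 | step 11 | (4S,4aR)-7-(benzyloxy)-4-[4-(benzyloxy)-8-methoxynaphthalen-1-yl]-8-hydroxy-3,4,4a,5-tetrahydronaphthalen-1(2H)-one | COc1cccc2c(OCc3ccccc3)ccc([C@H]3CCC(=O)C4=C(O)C(OCc5ccccc5)=CC[C@H]34)c12
F0 | step 6 | none | none
F5 | step 4 | 4-(1,4-dioxaspiro[4.5]decan-8-yl)-5-methoxynaphthalen-1-ol | COc1cccc2c(O)ccc(C3CCC4(CC3)OCCO4)c12
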